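## Plan

- Ring names: ring A is the phenol ring that carries the biaryl bond para to its OH; ring B is the phenol ring that carries it ortho to its OH.
- Retrosynthesis: after removal of two O-protecting groups, ring B is cut at two bonds, one between its chain-bearing carbon and the adjacent CH, the other between its oxygen-bearing carbon and the biaryl carbon. The oxygen-bearing and chain-bearing carbons form the polarised two-carbon unit of a siloxyalkyne. The two CH carbons, the methyl-bearing carbon and the biaryl carbon are C6, C5, C4 and C3 of a 3-aryl-4-methyl-2-pyrone, whose lactone bridge leaves as CO2.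
- Further cuts: the pyrone C3–aryl bond (Suzuki coupling), the ring A side chain (copper-catalysed alkyl–alkenyl coupling, rhodium-catalysed conjugate arylation) and the alkyne C–O bond (ynolate silylation).
- Forward: ring A is bought as an arylboronic acid and elaborated (steps 1–6). The pyrone is made from a keto acetal (steps 7–9) and joined to ring A (step 10). The alkyne comes from citronellal (steps 11–12). Ring B is formed last (step 13), followed by two deprotections (steps 14–15).
- Stereochemistry: the (S) centre on ring A is set by the rhodium/(R)-BINAP arylation of tert-butyl crotonate. The (S) centre on ring B is carried in from (S)-citronellal. Neither is touched afterwards.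

Key step: step 13

Remark: the target carries no descriptor for the biaryl axis, so the axis is treated as not stereogenic; rotamers that the bulky silyl ether may show are carried on together and converge after desilylation.

## Route

Step 1
Reactants: 1 (2-methoxy-4-methylphenyl)boronic acid; 2 tert-butyl (E)-but-2-enoate
Product: 3 tert-butyl (3S)-3-(2-methoxy-4-methylphenyl)butanoate
Conditions: Rh(acac)(C2H4)2 (3 mol%), (R)-BINAP (4.5 mol%), 1 (2.5 equiv), dioxane/H2O 10:1, 100 °C
Reagents that add atoms: none
Why: Hayashi–Miyaura rhodium-catalysed asymmetric 1,4-addition of an arylboronic acid to an (E)-enoate, in which (S)-BINAP is known to give (R)-3-arylbutanoates from crotonates, so (R)-BINAP should deliver the aryl group to the opposite face of C3 and set the (S) centre of the ring A side chain.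

Step 2
Reactants: 3 tert-butyl (3S)-3-(2-methoxy-4-methylphenyl)butanoate
Product: 4 tert-butyl (3S)-3-(5-bromo-2-methoxy-4-methylphenyl)butanoate
Conditions: N-bromosuccinimide (1.05 equiv), MeCN, 0 → 23 °C, dark
Reagents that add atoms: N-bromosuccinimide, O=C1CCC(=O)N1Br
Why: Electrophilic aromatic bromination goes para to the methoxy group, the only strongly activated and unhindered position, and is placed here because the later trisubstituted alkene would not survive it.

Step 3
Reactants: 4 tert-butyl (3S)-3-(5-bromo-2-methoxy-4-methylphenyl)butanoate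
Product: 5 (3S)-3-(5-bromo-2-methoxy-4-methylphenyl)butan-1-ol
Conditions: iBu2AlH (2.5 equiv), CH2Cl2, −78 → 0 °C; aq. KNaC4H4O6 (potassium sodium tartrate) work-up
Reagents that add atoms: none
Why: Hydride reduction of the ester to the primary alcohol with iBu2AlH, which should leave the aryl bromide and the benzylic stereocentre untouched.

Step 4
Reactants: 5 (3S)-3-(5-bromo-2-methoxy-4-methylphenyl)butan-1-ol
Product: 6 1-bromo-5-[(2S)-4-iodobutan-2-yl]-4-methoxy-2-methylbenzene
Conditions: I2 (1.2 equiv), PPh3 (1.2 equiv), imidazole (1.5 equiv), CH2Cl2, 0 → 23 °C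
Reagents that add atoms: iodine, II
Why: Appel-type iodination (Garegg–Samuelsson conditions) converts the primary alcohol into the iodide by backside displacement of the oxyphosphonium group by iodide, two carbons away from the stereocentre.

Step 5
Reactants: 6 1-bromo-5-[(2S)-4-iodobutan-2-yl]-4-methoxy-2-methylbenzene; 7 2-methylprop-1-enylmagnesium bromide
Product: 8 1-bromo-4-methoxy-2-methyl-5-[(2S)-6-methylhept-5-en-2-yl]benzene
Conditions: 7 (2.0 equiv, THF solution), CuI (10 mol%), THF, −30 → 0 °C
Reagents that add atoms: none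
Why: Copper-catalysed Grignard cross-coupling (Kochi type) of a primary alkyl iodide with an alkenyl Grignard reagent, the standard way to complete this bisabolane side chain, with the aryl bromide expected to be inert at low temperature.

Step 6
Reactants: 8 1-bromo-4-methoxy-2-methyl-5-[(2S)-6-methylhept-5-en-2-yl]benzene
Product: 9 2-{4-methoxy-2-methyl-5-[(2S)-6-methylhept-5-en-2-yl]phenyl}-4,4,5,5-tetramethyl-1,3,2-dioxaborolane
Conditions: bis(pinacolato)diboron (1.3 equiv), Pd(dppf)Cl2 (5 mol%), KOAc (3 equiv), dioxane, 90 °C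
Reagents that add atoms: bis(pinacolato)diboron, CC1(C)OB(OC1(C)C)B1OC(C)(C)C(C)(C)O1
Why: Miyaura borylation of the aryl bromide, in which the weak base KOAc prevents onward Suzuki coupling and the isolated trisubstituted alkene is not engaged.

Step 7
Reactants: 10 4,4-dimethoxybutan-2-one; 11 tert-butyl 2-(diethoxyphosphoryl)acetate
Product: 12 tert-butyl 5,5-dimethoxy-3-methylpent-2-enoate (E/Z mixture)
Conditions: NaH (1.2 equiv), THF, 0 → 65 °C
Reagents that add atoms: none
Why: Horner–Wadsworth–Emmons olefination of the methyl ketone with a stabilised phosphonate, where both alkene isomers are usable because they should equilibrate under the acid of step 8.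

Step 8
Reactants: 12 tert-butyl 5,5-dimethoxy-3-methylpent-2-enoate (E/Z mixture)
Product: 15 4-methyl-2H-pyran-2-one, via 5,5-dimethoxy-3-methylpent-2-enoic acid 13 (not isolated), via 6-methoxy-4-methyl-5,6-dihydro-2H-pyran-2-one 14 (not isolated)
Conditions: TsOH·H2O (10 mol%), toluene, 110 °C, slow distillation of MeOH
Reagents that add atoms: none
Why: Acid-catalysed cascade of tert-butyl ester cleavage, acetal ionisation, lactonisation of the acid onto the oxocarbenium ion and elimination of methanol, driven by loss of the volatiles and by formation of the conjugated 2-pyrone, with the E and Z enoates interconverting through the methoxydiene.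

Step 9
Reactants: 15 4-methyl-2H-pyran-2-one
Product: 17 3-bromo-4-methyl-2H-pyran-2-one, via 3,6-dibromo-4-methyl-3,6-dihydro-2H-pyran-2-one 16 (not isolated)
Conditions: Br2 (1.05 equiv), CH2Cl2, 0 → 23 °C, dark; then Et3N (1.5 equiv), 0 °C
Reagents that add atoms: bromine, BrBr
Why: Bromination–dehydrobromination of a 2-pyrone, known to give the 3-bromo compound for the parent ring; attack at C3 gives a cation stabilised by the C4 methyl group and the ring oxygen, bromide adds at C6, and Et3N removes the acidic C3 hydrogen with loss of the C6 bromide.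

Step 10
Reactants: 9 2-{4-methoxy-2-methyl-5-[(2S)-6-methylhept-5-en-2-yl]phenyl}-4,4,5,5-tetramethyl-1,3,2-dioxaborolane; 17 3-bromo-4-methyl-2H-pyran-2-one
Product: 18 3-{4-methoxy-2-methyl-5-[(2S)-6-methylhept-5-en-2-yl]phenyl}-4-methyl-2H-pyran-2-one
Conditions: Pd(OAc)2 (5 mol%), SPhos (10 mol%), K3PO4 (3 equiv), toluene/H2O 10:1, 80 °C
Reagents that add atoms: none
Why: Suzuki–Miyaura coupling of a 3-bromo-2-pyrone with the aryl boronate, using the biaryl phosphine SPhos to bring about transmetalation and reductive elimination at a carbon flanked on both sides.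

Step 11
Reactants: 19 (3S)-3,7-dimethyloct-6-enal ((S)-citronellal)
Product: 21 (3S)-3,7-dimethyloct-6-en-1-yne, via (3S)-3,7-dimethylocta-1,6-dien-1-yl nonaflate 20 (not isolated)
Conditions: C4F9SO2F (1.3 equiv), phosphazene base BTPP (tert-butylimino-tri(pyrrolidino)phosphorane, 2.6 equiv), DMF, −20 → 23 °C
Reagents that add atoms: none
Why: One-pot conversion of an enolisable aldehyde into a terminal alkyne by O-sulfonylation of the enolate to the alkenyl nonaflate and base-induced β-elimination of nonaflate, so that C1 and C2 of citronellal become the alkyne while the C3 stereocentre, which has no acidifying neighbour, is not touched.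

Step 12
Reactants: 21 (3S)-3,7-dimethyloct-6-en-1-yne
Product: 24 {[(3S)-3,7-dimethyloct-6-en-1-yn-1-yl]oxy}tri(propan-2-yl)silane, via lithium acetylide 22 (not isolated), via lithium ynolate 23 (not isolated)
Conditions: LiN(SiMe3)2 (2.3 equiv), anhydrous tBuOOH (1.05 equiv), THF, −78 → 0 °C; then iPr3SiOTf (1.2 equiv), −78 °C
Reagents that add atoms: tert-butyl hydroperoxide, CC(C)(C)OO; triisopropylsilyl trifluoromethanesulfonate, CC(C)[Si](C(C)C)(C(C)C)OS(=O)(=O)C(F)(F)F
Why: Oxidation of the lithium acetylide by lithium tert-butyl peroxide to the ynolate followed by O-silylation with the bulky silyl triflate, the standard route to triisopropylsilyl ynol ethers, under which the propargylic stereocentre is not deprotonated.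

Step 13
Reactants: 18 3-{4-methoxy-2-methyl-5-[(2S)-6-methylhept-5-en-2-yl]phenyl}-4-methyl-2H-pyran-2-one; 24 {[(3S)-3,7-dimethyloct-6-en-1-yn-1-yl]oxy}tri(propan-2-yl)silane
Product: 26 {2-[4-methoxy-2-methyl-5-((2S)-6-methylhept-5-en-2-yl)phenyl]-3-methyl-6-[(2S)-6-methylhept-5-en-2-yl]phenoxy}tri(propan-2-yl)silane, via bridged bicyclic lactone 25 (not isolated)
Conditions: 24 (2.0 equiv), AgNTf2 (10 mol%), 2,6-di-tert-butyl-4-methylpyridine (20 mol%), 4 Å MS, ClCH2CH2Cl, 23 → 70 °C
Reagents that add atoms: none
Why: Proposed new method: the silver cation, held on the pyrone carbonyl oxygen and in reversible contact with the alkyne, should give the pyrone 2-oxypyrylium character, so that the nucleophilic alkyne carbon (the one carrying the side chain) attacks the unsubstituted C6 and the resulting silyl ketenium carbon is captured by the dienolate at C3, a polar and possibly stepwise inverse-electron-demand [4+2] addition; the closest known reaction types are the Diels–Alder reaction of 2-pyrones with ynamines or alkoxyalkynes followed by loss of CO2 and the AgNTf2-catalysed formal cycloaddition of siloxyalkynes with 1,2-diazines. Ring B is closed by this intermolecular [4+2] annulation of the pyrone C3–C6 diene with the two alkyne carbons (chain-bearing carbon to C6 first, oxygen-bearing carbon to C3 second, the latter a six-membered closure onto a linear carbon), and the bridged lactone 25 then aromatises by retro-[4+2] extrusion of CO2, which makes the sequence irreversible. No stereocentre is created: both side-chain centres are spectators, the two diastereomeric bridged lactones collapse to one arene, and the biaryl axis is not fixed. The step needs a single orientation of the alkyne, which is secured by polarity matching (nucleophilic alkyne carbon to electrophilic C6, oxygen-bearing carbon to nucleophilic C3) and reinforced by the fully substituted C3=C4 bond, which disfavours attack at C4 and [2+2] closure. The hindered pyridine and the molecular sieves keep HNTf2 from protonating 24, so that its trisubstituted alkene should not be drawn into a ketenium–olefin cyclisation.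

Step 14
Reactants: 26 {2-[4-methoxy-2-methyl-5-((2S)-6-methylhept-5-en-2-yl)phenyl]-3-methyl-6-[(2S)-6-methylhept-5-en-2-yl]phenoxy}tri(propan-2-yl)silane
Product: 27 2-{4-methoxy-2-methyl-5-[(2S)-6-methylhept-5-en-2-yl]phenyl}-3-methyl-6-[(2S)-6-methylhept-5-en-2-yl]phenol
Conditions: Bu4NF (1.5 equiv), THF, 0 → 23 °C; water work-up
Reagents that add atoms: none
Why: Fluoride-induced cleavage of the aryl silyl ether, driven by the Si–F bond strength and the phenoxide leaving group, to which the methyl ether and both alkenes are inert.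

Step 15
Reactants: 27 2-{4-methoxy-2-methyl-5-[(2S)-6-methylhept-5-en-2-yl]phenyl}-3-methyl-6-[(2S)-6-methylhept-5-en-2-yl]phenol
Product: 28 2-{4-hydroxy-2-methyl-5-[(2S)-6-methylhept-5-en-2-yl]phenyl}-3-methyl-6-[(2S)-6-methylhept-5-en-2-yl]phenol (CNP0290341.1)
Conditions: NaSEt (6 equiv), DMF, 130 °C; then 1 M HCl, 0 °C
Reagents that add atoms: none
Why: Nucleophilic demethylation of the aryl methyl ether by ethanethiolate in hot DMF (bimolecular substitution at the methyl carbon), chosen because Lewis or protic acids such as BBr3 or HBr would attack the two trisubstituted alkenes.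

## Compound list

1 | (2-methoxy-4-methylphenyl)boronic acid | COc1cc(C)ccc1B(O)O | starting material
2 | tert-butyl (E)-but-2-enoate | C/C=C/C(=O)OC(C)(C)C | starting material
3 | tert-butyl (3S)-3-(2-methoxy-4-methylphenyl)butanoate | CC(C)(C)OC(=O)C[C@H](C)c1ccc(C)cc1OC | intermediate
4 | tert-butyl (3S)-3-(5-bromo-2-methoxy-4-methylphenyl)butanoate | CC(C)(C)OC(=O)C[C@H](C)c1cc(Br)c(C)cc1OC | intermediate
5 | (3S)-3-(5-bromo-2-methoxy-4-methylphenyl)butan-1-ol | OCC[C@H](C)c1cc(Br)c(C)cc1OC | intermediate
6 | 1-bromo-5-[(2S)-4-iodobutan-2-yl]-4-methoxy-2-methylbenzene | ICC[C@H](C)c1cc(Br)c(C)cc1OC | intermediate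
7 | 2-methylprop-1-enylmagnesium bromide | CC(C)=C[Mg]Br | starting material
8 | 1-bromo-4-methoxy-2-methyl-5-[(2S)-6-methylhept-5-en-2-yl]benzene | CC(C)=CCC[C@H](C)c1cc(Br)c(C)cc1OC | intermediate
9 | 2-{4-methoxy-2-methyl-5-[(2S)-6-methylhept-5-en-2-yl]phenyl}-4,4,5,5-tetramethyl-1,3,2-dioxaborolane | CC(C)=CCC[C@H](C)c1cc(B2OC(C)(C)C(C)(C)O2)c(C)cc1OC | intermediate
10 | 4,4-dimethoxybutan-2-one | COC(CC(C)=O)OC | starting material
11 | tert-butyl 2-(diethoxyphosphoryl)acetate | CCOP(=O)(CC(=O)OC(C)(C)C)OCC | starting material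
12 | tert-butyl 5,5-dimethoxy-3-methylpent-2-enoate (E/Z mixture) | COC(CC(C)=CC(=O)OC(C)(C)C)OC | intermediate
13 | 5,5-dimethoxy-3-methylpent-2-enoic acid (not isolated) | COC(CC(C)=CC(=O)O)OC | intermediate
14 | 6-methoxy-4-methyl-5,6-dihydro-2H-pyran-2-one (not isolated) | COC1CC(C)=CC(=O)O1 | intermediate
15 | 4-methyl-2H-pyran-2-one | Cc1ccoc(=O)c1 | intermediate
16 | 3,6-dibromo-4-methyl-3,6-dihydro-2H-pyran-2-one (not isolated) | CC1=CC(Br)OC(=O)C1Br | intermediate
17 | 3-bromo-4-methyl-2H-pyran-2-one | Cc1ccoc(=O)c1Br | intermediate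
18 | 3-{4-methoxy-2-methyl-5-[(2S)-6-methylhept-5-en-2-yl]phenyl}-4-methyl-2H-pyran-2-one | CC(C)=CCC[C@H](C)c1cc(-c2c(C)ccoc2=O)c(C)cc1OC | intermediate
19 | (3S)-3,7-dimethyloct-6-enal ((S)-citronellal) | CC(C)=CCC[C@H](C)CC=O | starting material
20 | (3S)-3,7-dimethylocta-1,6-dien-1-yl nonafluorobutane-1-sulfonate (E/Z, not isolated) | CC(C)=CCC[C@H](C)C=COS(=O)(=O)C(F)(F)C(F)(F)C(F)(F)C(F)(F)F | intermediate
21 | (3S)-3,7-dimethyloct-6-en-1-yne | CC(C)=CCC[C@H](C)C#C | intermediate
22 | lithium (3S)-3,7-dimethyloct-6-en-1-yn-1-ide (not isolated) | CC(C)=CCC[C@H](C)C#C[Li] | intermediate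
23 | lithium (3S)-3,7-dimethyloct-6-en-1-yn-1-olate (not isolated) | CC(C)=CCC[C@H](C)C#CO[Li] | intermediate
24 | {[(3S)-3,7-dimethyloct-6-en-1-yn-1-yl]oxy}tri(propan-2-yl)silane | CC(C)=CCC[C@H](C)C#CO[Si](C(C)C)(C(C)C)C(C)C | intermediate
25 | 4-aryl-5-methyl-7-[(2S)-6-methylhept-5-en-2-yl]-8-[tri(propan-2-yl)silyloxy]-2-oxabicyclo[2.2.2]octa-5,7-dien-3-one (aryl as in 18; both bridgehead configurations; not isolated) | O=C1OC2C=C(C)C1(c1cc([C@@H](C)CCC=C(C)C)c(OC)cc1C)C(O[Si](C(C)C)(C(C)C)C(C)C)=C2[C@@H](C)CCC=C(C)C | intermediate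
26 | {2-[4-methoxy-2-methyl-5-((2S)-6-methylhept-5-en-2-yl)phenyl]-3-methyl-6-[(2S)-6-methylhept-5-en-2-yl]phenoxy}tri(propan-2-yl)silane | CC(C)=CCC[C@H](C)c1cc(-c2c(C)ccc([C@@H](C)CCC=C(C)C)c2O[Si](C(C)C)(C(C)C)C(C)C)c(C)cc1OC | intermediate
27 | 2-{4-methoxy-2-methyl-5-[(2S)-6-methylhept-5-en-2-yl]phenyl}-3-methyl-6-[(2S)-6-methylhept-5-en-2-yl]phenol | CC(C)=CCC[C@H](C)c1cc(-c2c(C)ccc([C@@H](C)CCC=C(C)C)c2O)c(C)cc1OC | intermediate
28 | 2-{4-hydroxy-2-methyl-5-[(2S)-6-methylhept-5-en-2-yl]phenyl}-3-methyl-6-[(2S)-6-methylhept-5-en-2-yl]phenol (CNP0290341.1) | CC(C)=CCC[C@H](C)c1cc(-c2c(C)ccc([C@@H](C)CCC=C(C)C)c2O)c(C)cc1O | target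

## Step count and risks

Total steps: 15. Longest linear sequence: 10 (steps 1–6, 10, 13, 14, 15).

**1. Step 13 (carries the label "Proposed new method:").**
What may go wrong: the cycloaddition may not start because the pyrone carries a donor aryl group and no acceptor. On prolonged heating the siloxyalkyne may rearrange by silyl migration to a silylketene. Traces of acid may send the ketenium ion into cyclisation onto the side-chain alkene.
Fallback (known chemistry; sets out from 8, uses 9, comes back at 28): the biaryl bond is made by cross-coupling instead of by building ring B. Bromide 8 is reduced with Pd(OAc)2, PPh3 and HCO2Na in DMF at 80 °C to 2-methoxy-4-methyl-1-[(2S)-6-methylhept-5-en-2-yl]benzene F1. Directed ortho-lithiation with sec-BuLi and TMEDA in Et2O (−78 → 0 °C) can only occur between the methoxy and methyl groups, because the other ortho position carries the side chain. It gives {2-methoxy-6-methyl-3-[(2S)-6-methylhept-5-en-2-yl]phenyl}lithium F2, which is quenched with I2 to 2-iodo-3-methoxy-1-methyl-4-[(2S)-6-methylhept-5-en-2-yl]benzene F3. Suzuki–Miyaura coupling of F3 with boronate 9 (Pd(OAc)2, SPhos, K3PO4, toluene/H2O, 100 °C) should give 2-{4-methoxy-2-methyl-5-[(2S)-6-methylhept-5-en-2-yl]phenyl}-1-methoxy-3-methyl-6-[(2S)-6-methylhept-5-en-2-yl]benzene F4. NaSEt in DMF at 130 °C, followed by 1 M HCl, then cleaves both methyl ethers to give 28.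

**2. Step 9.**
What may go wrong: poor site selectivity, with bromine ending up at C5 or on the C4 methyl group instead of at C3, or over-bromination.
Fallback (sets out from 12, comes back at 17): bromine is placed on the open chain, where the position is fixed by the enoate α-carbon. Addition of Br2 to 12 in CH2Cl2 gives tert-butyl 2,3-dibromo-5,5-dimethoxy-3-methylpentanoate F5. Et3N removes the acidic C2 hydrogen with loss of the tertiary bromide to give tert-butyl 2-bromo-5,5-dimethoxy-3-methylpent-2-enoate F6. Under the conditions of step 8 (TsOH·H2O, toluene, 110 °C) F6 should pass through 2-bromo-5,5-dimethoxy-3-methylpent-2-enoic acid F7 and 3-bromo-6-methoxy-4-methyl-5,6-dihydro-2H-pyran-2-one F8 to 17.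

**3. Step 10.**
What may go wrong: ring opening of the bromopyrone by the aqueous base and protodeboronation of the electron-rich, ortho-substituted boronate may outrun a slow transmetalation at the doubly flanked C3.
Fallback (sets out from 8, comes back at 18): a Stille coupling without aqueous base replaces the Suzuki coupling. Bromide 8 is stannylated with Me3SnSnMe3 and Pd(PPh3)4 in toluene at 100 °C to trimethyl{4-methoxy-2-methyl-5-[(2S)-6-methylhept-5-en-2-yl]phenyl}stannane F9. F9 is coupled with 17 using Pd(PPh3)4, CuI (10 mol%) and CsF (2 equiv) in DMF at 60 °C, conditions established for 3-bromo-2-pyrones, to give 18.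

## Further compounds

F1 | step 13 | 2-methoxy-4-methyl-1-[(2S)-6-methylhept-5-en-2-yl]benzene | CC(C)=CCC[C@H](C)c1ccc(C)cc1OC
F2 | step 13 | {2-methoxy-6-methyl-3-[(2S)-6-methylhept-5-en-2-yl]phenyl}lithium | CC(C)=CCC[C@H](C)c1ccc(C)c([Li])c1OC
F3 | step 13 | 2-iodo-3-methoxy-1-methyl-4-[(2S)-6-methylhept-5-en-2-yl]benzene | CC(C)=CCC[C@H](C)c1ccc(C)c(I)c1OC
F4 | step 13 | 2-{4-methoxy-2-methyl-5-[(2S)-6-methylhept-5-en-2-yl]phenyl}-1-methoxy-3-methyl-6-[(2S)-6-methylhept-5-en-2-yl]benzene | CC(C)=CCC[C@H](C)c1cc(-c2c(C)ccc([C@@H](C)CCC=C(C)C)c2OC)c(C)cc1OC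
F5 | step 9 | tert-butyl 2,3-dibromo-5,5-dimethoxy-3-methylpentanoate | COC(CC(C)(Br)C(Br)C(=O)OC(C)(C)C)OC
F6 | step 9 | tert-butyl 2-bromo-5,5-dimethoxy-3-methylpent-2-enoate | COC(CC(C)=C(Br)C(=O)OC(C)(C)C)OC
F7 | step 9 | 2-bromo-5,5-dimethoxy-3-methylpent-2-enoic acid | COC(CC(C)=C(Br)C(=O)O)OC
F8 | step 9 | 3-bromo-6-methoxy-4-methyl-5,6-dihydro-2H-pyran-2-one | COC1CC(C)=C(Br)C(=O)O1
F9 | step 10 | trimethyl{4-methoxy-2-methyl-5-[(2S)-6-methylhept-5-en-2-yl]phenyl}stannane | CC(C)=CCC[C@H](C)c1cc([Sn](C)(C)C)c(C)cc1OC
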